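Both terpene rings are the same (3R,4R)-p-menth-1-en-3-yl unit (p-menthane numbering: C1 carries CH3, C3 the arene, C4 the isopropyl group) on C3′ and C5′ of the phloroglucinol ring. One C10 allyl-cation precursor, used twice in a final Friedel–Crafts step, therefore suffices. Its six-membered ring is cut into C2–C1–C6 and C3–C4–C5, exploiting that C4 is the central carbon of a hidden 2-isopropylacrolein. The key step is a catalytic asymmetric [3+3] Michael/protonation/Wittig annulation of that enal with a keto ester ylide. It forms C5–C6 and C2–C3, closes the ring and sets C4, which later relays C3. Its precursors are two acyclic, achiral fragments.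

Key step: step 3

Assumption: the (S)-configured diamine salt is taken to deliver the proton to the enamine face that gives 4R; should the sense be opposite, the equally accessible (R)-diamine is used.
Assumption: 11 is bought as the natural product pinocembrin chalcone.

Step 1
Reactants: 1 3-methylbutanal (isovaleraldehyde)
Product: 2 3-methyl-2-methylidenebutanal (2-isopropylacrolein)
Conditions: 37% aq. HCHO, pyrrolidine (10 mol%), EtCO2H (10 mol%), i-PrOH, 45 °C
Reagents that add atoms: formaldehyde, C=O
Why: Amine-catalysed Mannich condensation/elimination (α-methylenation of an aldehyde): the enamine of 1 attacks the formaldehyde-derived iminium ion and β-elimination of the amine leaves the 2-substituted acrolein, which has no α-hydrogen left for further reaction; no stereocentre is formed.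

Step 2
Reactants: 3 tert-butyl 4-chloro-3-oxobutanoate
Product: 5 tert-butyl 3-oxo-4-(triphenylphosphoranylidene)butanoate, via phosphonium chloride 4 (not isolated)
Conditions: PPh3, toluene, 50 °C; then aq. Na2CO3, CH2Cl2, rt
Reagents that add atoms: triphenylphosphine, c1ccc(cc1)P(c1ccccc1)c1ccccc1
Why: SN2 quaternisation of PPh3 by the α-chloro ketone and deprotonation of the acidic P–CH2–C=O position with mild aqueous base is the standard preparation of a stabilised acyl ylide and leaves the ester-flanked methylene free as the later Michael donor; no stereocentre is formed.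

Step 3
Reactants: 2 3-methyl-2-methylidenebutanal; 5 tert-butyl 3-oxo-4-(triphenylphosphoranylidene)butanoate
Product: 7 tert-butyl (5R)-2-oxo-5-(propan-2-yl)cyclohex-3-ene-1-carboxylate (epimers at C1), via formyl ylide 6 (not isolated)
Conditions: (2S)-N1,N1-diethyl-3,3-dimethylbutane-1,2-diamine·CF3SO3H (20 mol%), CHCl3, −20 °C to rt, slow addition of 2
Reagents that add atoms: none
Why: Proposed new method: the free NH2 group of the catalyst condenses with 2 to an iminium ion, the C6 methylene of 5 (between ketone and ester) adds to its unsubstituted terminus C5 (bond C5–C6), the resulting enamine is protonated at C4 by the neighbouring ammonium group, and after hydrolysis the formyl carbon C3 of 6 is taken at once by the ylide carbon C2 in an intramolecular Wittig reaction (bond C2–C3, loss of Ph3PO). The closest known reaction types are the tandem Michael/intramolecular Wittig [3+3] cyclohexenone annulation of this ylide class with enals (base-mediated, or enantioselective under secondary-amine catalysis with β-substituted enals) and the primary-amine-catalysed conjugate addition/enantioselective enamine protonation of 2-alkylacroleins, whose merger is untested. The single ring closes by 6-exo-trig attack of C2 on the C3 carbonyl group and collapse of the oxaphosphetane, which in a six-membered ring can only give the cis olefin. C4, the only lasting new stereocentre, is controlled by the catalyst through face-selective internal proton delivery, whereas C6 is a labile β-keto ester centre that disappears in step 4. The step needs 1,4- before 1,2-reaction, secured by the open CH2 terminus of 2, its hindered α-branched formyl group and the low carbonyl reactivity of a stabilised ylide, and it needs the catalyst salt to survive, which holds because an acyl ylide is a far weaker base than a trialkylamine. It also needs ring closure to outrun enolisation of 6, which the intramolecular, essentially neutral Wittig step should secure.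

Step 4
Reactants: 7 tert-butyl (5R)-2-oxo-5-(propan-2-yl)cyclohex-3-ene-1-carboxylate
Product: 9 (R)-cryptone [(4R)-4-(propan-2-yl)cyclohex-2-en-1-one], via β-keto acid 8 (not isolated)
Conditions: CF3CO2H/CH2Cl2 (1:4), 0 °C to rt; evaporate; toluene, 40 °C
Reagents that add atoms: none
Why: Acidolysis of the tert-butyl ester (loss of isobutene) and spontaneous six-centre decarboxylation of the β-keto acid remove the activating group under base-free, mild conditions in which the γ-stereocentre C4 of the enone should not enolise.

Step 5
Reactants: 9 (R)-cryptone
Product: 10 (4R)-1-methyl-4-(propan-2-yl)cyclohex-2-en-1-ol (p-menth-2-en-1-ol, both C1 epimers)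
Conditions: MeLi, Et2O, −78 °C; then H2O
Reagents that add atoms: methyllithium, [Li]C
Why: 1,2-Addition of a hard organolithium to the enone carbonyl at low temperature outruns deprotonation; the new carbinol centre C1 forms as a mixture, which is irrelevant because C1 becomes sp2 again in step 6, and C4 is untouched.

Step 6
Reactants: 10 (4R)-1-methyl-4-(propan-2-yl)cyclohex-2-en-1-ol (2.3 equiv); 11 (E)-2′,4′,6′-trihydroxychalcone
Product: 13 neolinderachalcone, via monoalkylated chalcone 12 (not isolated)
Conditions: BF3·OEt2 (30 mol%), 4 Å molecular sieves, 1,4-dioxane/CH2Cl2, 0 °C to rt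
Reagents that add atoms: none
Why: Twofold Friedel–Crafts allylation of an acylphloroglucinol by a cyclic tertiary allylic alcohol, a known reaction type: ionisation of 10 gives the C1–C2–C3 allyl cation, C3′ and then C5′ of the arene attack its less hindered secondary terminus C3 on the face anti to the C4 isopropyl group, which sets both C3 centres trans (3R,4R), restores the C1=C2 olefin, and, because two units are paired, diverts residual minor enantiomer of 10 mainly into a separable meso-type diastereomer (Horeau-type amplification).

Compound list
1 | 3-methylbutanal | CC(C)CC=O | starting material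
2 | 3-methyl-2-methylidenebutanal (2-isopropylacrolein) | C=C(C=O)C(C)C | intermediate
3 | tert-butyl 4-chloro-3-oxobutanoate | CC(C)(C)OC(=O)CC(=O)CCl | starting material
4 | [4-(tert-butoxy)-2,4-dioxobutyl]triphenylphosphonium chloride | CC(C)(C)OC(=O)CC(=O)C[P+](c1ccccc1)(c1ccccc1)c1ccccc1.[Cl-] | intermediate
5 | tert-butyl 3-oxo-4-(triphenylphosphoranylidene)butanoate | CC(C)(C)OC(=O)CC(=O)C=P(c1ccccc1)(c1ccccc1)c1ccccc1 | intermediate
6 | tert-butyl (4R)-4-formyl-5-methyl-2-[(triphenylphosphoranylidene)acetyl]hexanoate (C2 epimers) | O=C[C@@H](C(C)C)CC(C(=O)OC(C)(C)C)C(=O)C=P(c1ccccc1)(c1ccccc1)c1ccccc1 | intermediate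
7 | tert-butyl (5R)-2-oxo-5-(propan-2-yl)cyclohex-3-ene-1-carboxylate (C1 epimers) | O=C1C=C[C@@H](C(C)C)CC1C(=O)OC(C)(C)C | intermediate
8 | (5R)-2-oxo-5-(propan-2-yl)cyclohex-3-ene-1-carboxylic acid | O=C1C=C[C@@H](C(C)C)CC1C(=O)O | intermediate
9 | (R)-cryptone, (4R)-4-(propan-2-yl)cyclohex-2-en-1-one | O=C1C=C[C@@H](C(C)C)CC1 | intermediate
10 | (4R)-1-methyl-4-(propan-2-yl)cyclohex-2-en-1-ol (C1 epimers) | CC1(O)C=C[C@@H](C(C)C)CC1 | intermediate
11 | (E)-3-phenyl-1-(2,4,6-trihydroxyphenyl)prop-2-en-1-one (2′,4′,6′-trihydroxychalcone) | O=C(/C=C/c1ccccc1)c1c(O)cc(O)cc1O | starting material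
12 | (E)-1-{2,4,6-trihydroxy-3-[(1R,6R)-3-methyl-6-(propan-2-yl)cyclohex-2-en-1-yl]phenyl}-3-phenylprop-2-en-1-one | CC1=C[C@H](c2c(O)cc(O)c(C(=O)/C=C/c3ccccc3)c2O)[C@@H](C(C)C)CC1 | intermediate
13 | neolinderachalcone, (E)-1-{2,4,6-trihydroxy-3,5-bis[(1R,6R)-3-methyl-6-(propan-2-yl)cyclohex-2-en-1-yl]phenyl}-3-phenylprop-2-en-1-one | CC1=C[C@H](c2c(O)c(C(=O)/C=C/c3ccccc3)c(O)c([C@H]3C=C(C)CC[C@@H]3C(C)C)c2O)[C@@H](C(C)C)CC1 | target

Total step count: 6. Longest linear sequence: 5 (steps 1, 3, 4, 5, 6).

Steps most likely to fail

Risk 1, step 3 (bears the label).
- What may go wrong: the uncatalysed conjugate addition may compete with the iminium path. The enamine protonation may be poorly face-selective or reversible. Intermolecular olefination of the formyl group may intervene.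
- Fallback: it sets out from 2 and 5 and comes back at 9, and it uses known chemistry that separates ring construction from stereocontrol while the ring atoms still stem from the same [3+3] annulation. The annulation is run in its established base-mediated form (catalytic NaH, THF, rt) to give the racemic keto ester F1. CF3CO2H as in step 4 gives racemic cryptone F2. H2 over Pd/C in EtOAc removes olefin and stereocentre to give achiral 4-isopropylcyclohexanone F3. Enantioselective deprotonation with LiN[(R)-CHMePh]2 and LiCl in the presence of Me3SiCl (THF, −95 °C, the antipodal amide if the sense demands it) gives the (S)-silyl enol ether F4. Saegusa–Ito oxidation (Pd(OAc)2, MeCN) returns 9.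

Risk 2, step 6.
- What may go wrong: the second alkylation may stall through crowding. The chalcone may close by oxa-Michael addition under acid. The allyl cation may lose a proton, which gives dienes and, through re-protonation, loss of configurational integrity. A phenol may add to the ring olefin.
- Fallback: it sets out from 11 and 10 and comes back at 13, and it masks the enone as a flavanone. Compound 11 is closed (NaOAc, EtOH, reflux) to racemic pinocembrin F5. F5 is alkylated at C6 and C8 with 10 (BF3·OEt2, 1,4-dioxane, rt) to the bis(menthenyl)flavanone F6, whose C2 epimers are of no consequence. Concentrated aq. KOH/EtOH under argon followed by pouring into cold dilute HCl opens the pyranone ring by retro-oxa-Michael elimination to 13.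

Risk 3, step 5.
- What may go wrong: the basic organolithium may deprotonate the enone with erosion at C4. The tertiary allylic alcohol may ionise or dehydrate on work-up and chromatography.
- Fallback: it sets out from 9 and comes back at 13, and it avoids the alcohol altogether. Wittig methylenation (Ph3PCH3Br, KOt-Bu, THF, 0 °C) gives (R)-β-phellandrene F7. Under the acid conditions of step 6 with 11, F7 is protonated at its exocyclic CH2 to the same C1–C2–C3 allyl cation and is captured twice as before.

Further compounds
F1 | step 3 | racemic tert-butyl 2-oxo-5-(propan-2-yl)cyclohex-3-ene-1-carboxylate | O=C1C=CC(C(C)C)CC1C(=O)OC(C)(C)C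
F2 | step 3 | racemic cryptone | O=C1C=CC(C(C)C)CC1
F3 | step 3 | 4-(propan-2-yl)cyclohexan-1-one | O=C1CCC(C(C)C)CC1
F4 | step 3 | trimethyl{[(4S)-4-(propan-2-yl)cyclohex-1-en-1-yl]oxy}silane | C[Si](C)(C)OC1=CC[C@@H](C(C)C)CC1
F5 | step 6 | racemic pinocembrin (5,7-dihydroxyflavanone) | O=C1CC(c2ccccc2)Oc2cc(O)cc(O)c12
F6 | step 6 | 5,7-dihydroxy-6,8-bis[(1R,6R)-3-methyl-6-(propan-2-yl)cyclohex-2-en-1-yl]flavanone (C2 epimers) | O=C1CC(c2ccccc2)Oc2c1c(O)c([C@H]1C=C(C)CC[C@@H]1C(C)C)c(O)c2[C@H]1C=C(C)CC[C@@H]1C(C)C
F7 | step 5 | (R)-β-phellandrene, (6R)-3-methylidene-6-(propan-2-yl)cyclohex-1-ene | C=C1C=C[C@@H](C(C)C)CC1
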